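Its constants stand for no real mixture; the result is computed.

The step that makes spent catalyst gains more from heat than the release of product, by a factor of 13 against 11 from the coldest flask to the hottest. So what I watch in this run is the fraction of catalyst left, not the fraction of product made.

| flask | substrate | free catalyst | temperature | time | remark |
|---|---|---|---|---|---|
| south-east | 1.6 M | 160 mM | 35 °C | 40 s |  |
| north | 1.6 M | 160 mM |  | 40 s | at 35 °C until 20 s, from then on at 65 °C |
| north-east | 1.6 M | 160 mM | 50 °C | 40 s |  |
| south-west | 1.6 M | 160 mM | 65 °C | 40 s |  |

    substrate + free catalyst ⇌ catalyst intermediate A (K1 = 2.9 M⁻¹, k1 = 0.41 M⁻¹ s⁻¹, Ea1 = 47.0 kJ mol⁻¹, ΔH1 = 4.00 kJ mol⁻¹)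
    catalyst intermediate A → catalyst intermediate B (k2 = 0.11 s⁻¹, Ea2 = 71.0 kJ mol⁻¹)
    substrate + catalyst intermediate B → spent catalyst (k3 = 0.0021 M⁻¹ s⁻¹, Ea3 = 75.0 kJ mol⁻¹)
    catalyst intermediate B ⇌ free catalyst + product (K4 = 0.34 M, k4 = 0.80 s⁻¹, Ea4 = 68.0 kJ mol⁻¹, ΔH4 = −42.0 kJ mol⁻¹)
    (constants at 35 °C)

- percent here means substrate units held: one spent catalyst counts as two
- the constants hold at 35 °C; other temperatures follow from the activation energies and enthalpies

- the best flask by amount of product, in percent of the substrate charged; "all alike" if 1.5 percentage points covers them all (south-east / north / north-east / south-west / all alike)
- amount of product at the end, in percent of the substrate charged, south-east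
- amount of product at the end, in percent of the substrate charged, north
- amount of product at the end, in percent of the substrate charged, north-east
- amount of product at the end, in percent of the substrate charged, south-west

I reckon the south-west flask at 65 °C, and I ask how much product its catalyst can make before none is left. The first way is a plain balance. If every catalyst ends as spent catalyst, that form holds 20.0% of the substrate charged, so product stops at 80.0%.

The second way follows the catalyst round by round. In that flask the release runs at 8.43 s⁻¹ against 1.29 s⁻¹ for the step feeding it, so I hold catalyst intermediate B in balance with free catalyst and product. I also take catalyst intermediate A as steady. Dividing the rate of loss by the rate of rounds then cancels both substrate and free catalyst, and the chance that a round kills its catalyst is a toll times p, where p is the fraction of the charge made into product. At 65 °C the toll is 0.405.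

The toll is constant at a fixed temperature, so the chance of loss per round grows with p, and the losses add up as the square of p. The fraction of catalyst left is one minus the square of p over the ceiling, and the ceiling, the product fraction at which the catalyst is used up, is 70.3%. That is a turnover number of 7.03 rounds per catalyst. I count rounds as product, and at the ceiling the chance of loss is 0.285 per round, so the ceiling runs a little high.

The two ways part by 9.7 percentage points. The balance is the one that cheats, because it spends the whole substrate charge and so assumes live catalyst up to the last of it. I commit to the ceiling, which gives no figure for 40 s itself.

The forecast names south-west as best, with 20.5% south-east, 42% north, 43% north-east and 48% south-west, on the ground that “heating speeds turnover a great deal but brings stronger product inhibition”. Its south-west figure stands under my ceiling.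

The flasks give 20.7% south-east, 38.9% north, 40.2% north-east and 47.4% south-west, so south-west is best and the forecast holds. By 400 s the south-west flask reaches 66.9%, with spent catalyst at 96.7% of the catalyst charged and 13.4% of the substrate still there, which is below both the ceiling and the balance. At 40.0 s the square law puts spent catalyst at 45.5%, and the flask holds 50.1%.

In a neighbouring flask, the south-west flask with 0.40 M of free catalyst, the ceiling rises with the root of the charge to 111%, above the whole substrate charge, so my reckoning has the catalyst outlast the substrate there. That flask gives 58.4% with 10.0% of the substrate left, and at that product the square law gives 27.7% spent against the 31.5% it holds.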